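(All runs were generated by integration with constants of no real substance; noise was put on by code.)

A single-handed free catalyst passes reagent to a racemic substrate and makes left-handed product, and I take the racemization catalyst to interconvert the two substrates. I have to rank the set-ups below from the earlier closed runs.

in all of them: free catalyst 0.20 mM; added ligand 7.9 mM

| flask | left-handed substrate | right-handed substrate | reagent | racemization catalyst | remark | time |
|---|---|---|---|---|---|---|
| cedar | 0.020 M | 0.020 M | 0.060 M | 2 mM | run made earlier |  |
| larch | 0.028 M | 0.028 M | 0.060 M | 2 mM | run made earlier |  |
| oak | 0.044 M | 0.044 M | 0.060 M | 2 mM | run made earlier |  |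
| Thursday's | 0.020 M | 0.020 M | 0.0600 M | 2.0 mM | one stirred flow tank at steady state, fed with the mixture as stated, mean residence time 200 min |  |
| Sunday's | 0.020 M | 0.020 M | 0.0600 M | 2.0 mM | one stirred flow tank at steady state, fed with the mixture as stated, mean residence time 20 min |  |
| Saturday's | 0.020 M | 0.020 M | 0.0600 M (fed, over 10.0 min) | 2.0 mM | a stirred flask in which reagent is dosed at a steady rate over 10.0 min without added volume, worked up at 20 min | 20 min |
| Tuesday's | 0.020 M | 0.020 M | 0.0600 M | 2.0 mM | a closed flask charged with all of it at once and left for 20 min | 20 min |

| run | time / min | left-handed product / % |
|---|---|---|
| cedar | 0.667 | 4.0 |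
| cedar | 2.00 | 10.0 |
| cedar | 3.00 | 14.2 |
| cedar | 5.00 | 20.6 |
| cedar | 8.00 | 28.9 |
| cedar | 10.0 | 35.0 |
| cedar | 12.0 | 37.6 |
| larch | 0.667 | 3.7 |
| larch | 2.00 | 10.0 |
| larch | 3.00 | 13.0 |
| larch | 5.00 | 20.6 |
| larch | 8.00 | 28.1 |
| larch | 10.0 | 32.6 |
| larch | 12.0 | 37.0 |
| oak | 0.667 | 3.2 |
| oak | 2.00 | 9.3 |
| oak | 3.00 | 13.3 |
| oak | 5.00 | 19.3 |
| oak | 8.00 | 25.7 |
| oak | 10.0 | 29.5 |
| oak | 12.0 | 32.2 |

(each reading ± 0.5 percentage points)

- free catalyst is single-handed; left-handed substrate and right-handed substrate are mirror images of each other, charged as a racemate, each of them at the stated concentration
- the stated concentrations are those of everything mixed, before any reaction; amounts are the same in each set-up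
- the feed brings no volume worth counting
- the earlier runs were made in a closed, stirred flask

1. the set-up with the highest amount of left-handed product at the outlet or at the end, in percent of the left-handed substrate and right-handed substrate together put in ("none" if the first two lie within 2 percentage points) (Thursday's / Sunday's / Saturday's / Tuesday's / none)
2. amount of left-handed product at the outlet or at the end, in percent of the left-handed substrate and right-handed substrate together put in, Thursday's
3. amount of left-handed product at the outlet or at the end, in percent of the left-handed substrate and right-handed substrate together put in, Sunday's
4. amount of left-handed product at the outlet or at the end, in percent of the left-handed substrate and right-handed substrate together put in, Saturday's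
5. amount of left-handed product at the outlet or at the end, in percent of the left-handed substrate and right-handed substrate together put in, Tuesday's

I build Tuesday's flask one process at a time, writing P for left-handed product in percent of both substrates charged. First comes the main step alone. The cedar run reads 10.0% at 2.00 min, and the left-handed substrate is half of the charge, so I read a pseudo-first-order constant k of 0.112 min⁻¹. With this step alone, P reaches 44.7% in 20 min. The same curve gives 36.9% at 12.0 min, and cedar's reading there is 37.6%, which stands 0.70 percentage points higher against a scatter of 0.5 points on a reading. This comparison therefore does not show substrate crossing over, and crossing over remains my assumption.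

Next I add racemization. If the two hands stay about equal, the left-handed step drains the whole pool at 0.0558 min⁻¹, and P in 20 min rises to 67.2%.

Then I add the rest. I assume the rate follows reagent, which falls as it is used, and I replace its curve by its mean. In cedar, counting left-handed product as the reagent's sole use, the mean share of the charge is 0.875. I define the drain constant λ as the first-order rate at which the part of the charge not yet left-handed product falls, per minute of full reagent: 0.0449 min⁻¹, a reading that carries the scatter of cedar's last point. For Tuesday's the mean share depends on P, so I iterate. A first pass gives a share of 0.802 and P of 51.4%. A second pass gives a share of 0.829 and P of 52.5%.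

The forecast names Thursday's as best, with 80% there, 39% for Sunday's, 43% for Saturday's and 50% for Tuesday's, “assuming the catalysts survive beyond the observed 12 min”. My figure for Tuesday's stands 2.5 points above the forecast's.

The flask gives 67.9% for Thursday's, more than any other set-up, and that is where it parts from the forecast, by 12 points. Sunday's gives 38.2%, Saturday's 43.3% and Tuesday's 50.0%.

    reagent + free catalyst + left-handed substrate → free catalyst + left-handed product (k = 160 L² mol⁻² s⁻¹)
    reagent + free catalyst + right-handed substrate → free catalyst + right-handed product (k = 39.0 L² mol⁻² s⁻¹)
    left-handed substrate + racemization catalyst ⇌ right-handed substrate + racemization catalyst, rate k3*[racemization catalyst]*[left-handed substrate] forward; the back reaction follows from the equilibrium constant (k = 2.10 L mol⁻¹ s⁻¹)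
    racemization catalyst + added ligand ⇌ idle complex, settled at all times (K = 4.90 L mol⁻¹)

A neighbour of Tuesday's is charged with 0.10 M of reagent. I scale the drain constant with the charge to 0.0749 min⁻¹. The first pass gives a mean share of 0.845 and P of 71.8%, and the second gives 72.3%. That flask gives 63.6%, lower than my figure by 8.7 points, and it ends with 18.8% as right-handed product.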